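Slowness is the complaint about this flask: what holds the chain back, and does more scavenger pay?

    initiator → 2 initiating radical (k1 = 5.7 × 10⁻⁵ s⁻¹)
    starting material + initiating radical → capped initiator + first chain carrier (k2 = 1.8 × 10⁶ M⁻¹ s⁻¹)
    reagent + first chain carrier ⇌ product + second chain carrier (K3 = 0.12, k3 = 27000 M⁻¹ s⁻¹)
    starting material + second chain carrier → released group + first chain carrier (k4 = 1.1 × 10⁵ M⁻¹ s⁻¹)
    2 first chain carrier → ended chains (k5 = 6.6 × 10⁷ M⁻¹ s⁻¹)
    reagent + released group ⇌ idle adduct, settled at all times (K6 = 36 M⁻¹)
    scavenger + released group → scavenged by-product (k7 = 3.3 M⁻¹ s⁻¹)

in all of them: starting material 0.020 M; reagent 2.00 equiv; initiator 0.61 mol%; time 20 min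

| charge | scavenger |
|---|---|
| Thursday's | 1.00 equiv |
| Tuesday's | 1.30 equiv |
| Friday's | 1.70 equiv |

* part of the starting material that has reacted at the end, Thursday's
* part of the starting material that has reacted at the end, Tuesday's
* part of the starting material that has reacted at the end, Friday's
* what raising the equivalents of scavenger from its lowest to its highest value here does to the part of the starting material that has reacted (changes below 5 percentage points count as none) (no change / it falls / it rises)

- in percentages every species weighs as the starting material in it: one ended chains counts as two
- for released group the idle adduct is counted in
- a step written with two of one species runs at k times the square of its concentration and takes two of it each time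
- run time (Thursday's): 20 min

**How much first chain carrier stands in the flask?** The half-life of the initiator by its own breakdown is 3.4 h, longer than the run of 20 min, so I hold the initiator at its charge. Each initiator gives two initiating radicals, each of those gives one first chain carrier, and the ending step takes two at a time. Making and ending therefore balance at 1.03 × 10⁻⁸ M, which is 5.13 × 10⁻⁷ of the charge.

**What does that do to the reagent?** It is consumed pseudo-first-order, and over the run that constant amounts to 0.333 per unit of reagent. As a first guess I freeze the reagent at its two equivalents and let every second chain carrier go forward, which gives 66.5 % of the charge; that is a starting figure for the round and no more, since the reagent in fact falls as it is used.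

**Does every one go forward?** No. It can attack starting material or return on product. The reverse constant of the reagent step over the forward constant of the starting-material step is the return ratio, 2.05. If the second chain carrier is used as fast as it is made, the forward share is one over one plus the return ratio times product over starting material, both as fractions of the charge. No scavenger appears in it.

**Then reckon.** I take the forward share and the reagent at mid-run, with the reacted part midway. Putting 66.5 % back gives a forward share of 0.495 and a new answer of 27.5 %. The answer swings, so I go round from the mean, 47.0 %, which returns 36.1 %. The next mean, 41.5 %, returns 38.8 %. I commit to that for Thursday's, Tuesday's and Friday's alike.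

**And the scavenger?** It reaches the chain by one path: released group holding reagent as idle adduct. In Thursday's, free released group has a half-life of 0.18 min against scavenger, shorter than the run, so I balance it against its release. At the opening rate and full scavenger charge, that idles 0.605 % of the reagent. The conversion then shifts by 0.23 percentage points, less than the 5 points that counts, so I expect no change.

The forecast gave 38.1 %, 38.2 % and 38.2 %, with no change, on the ground that “the reverse of step 3 as product builds up holds conversion to roughly 38% in 20 min”.

The flask gives 38.0 %, 38.0 % and 38.0 % for Thursday's, Tuesday's and Friday's, against my 38.8 %, with no change: the span of scavenger moves the conversion by 0.045 points. In Tuesday's, the making of second chain carrier over its use, each step taken net, stands at 1.00 at 20.0 min. The return ratio puts Tuesday's forward share at 0.443 at that time. The neighbour flask with 5.00 equiv of reagent reaches 65.5 %, where the same ratio leaves a forward share of 0.204.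

Its constants are assumed; the rest is arithmetic.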